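**Assumption:** the silylated reagents 2, 4 and 6 are treated as catalogue items (each is otherwise one silylation from glycolic acid, 4-bromoguaiacol or vanillin). Lignan numbering is used: C7/C8/C9 for the ring-aryl half, primes for the carbinol half.

## Retrosynthetic overview

1. The only bought stereocentre is C5 of the cellulose-derived butenolide (S)-HBO **1**; it relays to C8, which then controls C7 and C8′ (and through C8′, C7′).
2. C8–C9: the silyloxymethyl radical from acid **2** adds anti to the C5 substituent of **1**, giving **3**.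
3. C7–aryl (key, photochemical, new): the C5 hydroxymethyl of **3** is exchanged for the aryl group of bromide **4**, giving trans lactone **5**.
4. C8′–C7′: anti-aldol of lactone **5** with aldehyde **6** gives **7**.
5. Rings: the lactone ring of **1** is carried to **7**, opened to triol **8**, and re-closed as the only new ring (THF, O–C9′) in **9**; desilylation gives target **10**.

## Route

**Step 1**
Reactants: **1** (S)-5-(hydroxymethyl)furan-2(5H)-one [(S)-HBO]; **2** 2-[(tert-butyldimethylsilyl)oxy]acetic acid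
Product: **3** (4R,5S)-4-{[(tert-butyldimethylsilyl)oxy]methyl}-5-(hydroxymethyl)oxolan-2-one (4,5-trans)
Conditions: Ir[dF(CF3)ppy]2(dtbbpy)PF6 (1 mol%), K2HPO4, DMF, blue LEDs, rt
Reagents that add atoms: **2**, TBSOCH2CO2H, CC(C)(C)[Si](C)(C)OCC(=O)O (delivers CH2OTBS; CO2 is lost)
Why: Photoredox decarboxylative Giese addition; the α-silyloxymethyl radical attacks C4 of the butenolide on the face anti to the C5 CH2OH group, which sets C8 (4R).

**Step 2**
Reactants: **3**; **4** (4-bromo-2-methoxyphenoxy)(tert-butyl)dimethylsilane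
Product: **5** (4R,5S)-5-{4-[(tert-butyldimethylsilyl)oxy]-3-methoxyphenyl}-4-{[(tert-butyldimethylsilyl)oxy]methyl}oxolan-2-one (4,5-trans)
Conditions: CeCl3 (10 mol%), n-Bu4NCl, NiBr2·dtbbpy (10 mol%), 2,4,6-collidine, MeCN, 390 nm LEDs, rt
Reagents that add atoms: **4**, COc1cc(Br)ccc1O[Si](C)(C)C(C)(C)C (delivers the aryl group; CH2O and HBr are lost)
Why: Proposed new method: the Ce(IV) alkoxide of the free primary alcohol undergoes LMCT homolysis, the alkoxy radical β-scissions to CH2O and the lactone-oxygen-stabilised C5 radical, and (dtbbpy)Ni(Ar)Br captures that radical and reductively eliminates on the face anti to the C4 CH2OTBS group (photoexcited Ce(III) turns the Ni cycle over), so C7 is re-set 5S/trans under control of C8; the closest known reactions are Ce-LMCT dehydroxymethylative functionalisation of simple primary alcohols and Ni/photoredox decarboxylative arylation of α-oxy acids (1,2-trans C-aryl furanosides), neither shown on a lactone carbinol or used to set a stereocentre this way.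

**Step 3**
Reactants: **5**; **6** 4-[(tert-butyldimethylsilyl)oxy]-3-methoxybenzaldehyde (TBS-vanillin)
Product: **7** (3R,4R,5S)-3-[(S)-hydroxy{4-[(tert-butyldimethylsilyl)oxy]-3-methoxyphenyl}methyl]-5-{4-[(tert-butyldimethylsilyl)oxy]-3-methoxyphenyl}-4-{[(tert-butyldimethylsilyl)oxy]methyl}oxolan-2-one (all-trans ring, anti aldol)
Conditions: LDA, THF, −78 °C; then **6**, −78 → −45 °C; AcOH quench
Reagents that add atoms: **6**, COc1cc(C=O)ccc1O[Si](C)(C)C(C)(C)C
Why: Lithium lactone-enolate aldol; the aldehyde approaches anti to the adjacent C4 substituent (sets C8′, 3,4-trans), and the ring-fixed E(O)-enolate reacts through a Zimmerman–Traxler chair to give the anti aldol, which is the 7′S carbinol (the lithium aldolate equilibrium favours the same isomer).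

**Step 4**
Reactants: **7**
Product: **8** (7S,8R,8′S,7′S)-triol: ArCH(OH)–CH(CH2OTBS)–CH(CH2OH)–CH(OH)Ar′, i.e. (1S,2R,3S,4S)-2-{[(tert-butyldimethylsilyl)oxy]methyl}-3-(hydroxymethyl)-1,4-bis{4-[(tert-butyldimethylsilyl)oxy]-3-methoxyphenyl}butane-1,4-diol
Conditions: LiBH4, THF, 0 °C → rt
Reagents that add atoms: none
Why: Hydride reduction of the lactone to the 1,4-diol turns the carbonyl into C9′H2OH without touching silyl ethers or any stereocentre, and removes the only epimerisable position (C8′).

**Step 5**
Reactants: **8**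
Product: **9** (S)-[(3S,4R,5S)-5-{4-[(tert-butyldimethylsilyl)oxy]-3-methoxyphenyl}-4-{[(tert-butyldimethylsilyl)oxy]methyl}oxolan-3-yl]{4-[(tert-butyldimethylsilyl)oxy]-3-methoxyphenyl}methanol
Conditions: TsCl (1.1 equiv), Et3N, DMAP (cat.), CH2Cl2, 0 °C → rt
Reagents that add atoms: none
Why: Primary-selective sulfonylation of C9′–OH followed by 5-exo-tet Williamson etherification by the C7 hydroxyl (retention at C7); attack by the C7′ hydroxyl would be a disfavoured 4-exo oxetane closure, and C9–O is masked as its TBS ether, so only the desired THF forms.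

**Step 6**
Reactants: **9**
Product: **10** (S)-[(3S,4R,5S)-5-(4-hydroxy-3-methoxyphenyl)-4-(hydroxymethyl)oxolan-3-yl](4-hydroxy-3-methoxyphenyl)methanol (target)
Conditions: TBAF, AcOH (buffer), THF, 0 °C → rt
Reagents that add atoms: none
Why: Fluoride desilylation of the two aryl and one primary TBS ethers under buffered conditions, which avoids quinone-methide formation and leaves all four stereocentres untouched.

## Compound list

1 | (S)-5-(hydroxymethyl)furan-2(5H)-one, (S)-HBO | OC[C@H]1OC(=O)C=C1 | starting material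
2 | 2-[(tert-butyldimethylsilyl)oxy]acetic acid | CC(C)(C)[Si](C)(C)OCC(=O)O | starting material
3 | (4R,5S)-4-(TBSO-methyl)-5-(hydroxymethyl)oxolan-2-one | OC[C@H]1OC(=O)C[C@@H]1CO[Si](C)(C)C(C)(C)C | intermediate
4 | (4-bromo-2-methoxyphenoxy)(tert-butyl)dimethylsilane | COc1cc(Br)ccc1O[Si](C)(C)C(C)(C)C | starting material
5 | (4R,5S)-5-(4-TBSO-3-methoxyphenyl)-4-(TBSO-methyl)oxolan-2-one | COc1cc([C@H]2OC(=O)C[C@@H]2CO[Si](C)(C)C(C)(C)C)ccc1O[Si](C)(C)C(C)(C)C | intermediate
6 | 4-[(tert-butyldimethylsilyl)oxy]-3-methoxybenzaldehyde | COc1cc(C=O)ccc1O[Si](C)(C)C(C)(C)C | starting material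
7 | (3R,4R,5S)-3-[(S)-hydroxy(4-TBSO-3-methoxyphenyl)methyl]-5-(4-TBSO-3-methoxyphenyl)-4-(TBSO-methyl)oxolan-2-one | COc1cc([C@H]2OC(=O)[C@@H]([C@H](O)c3ccc(O[Si](C)(C)C(C)(C)C)c(OC)c3)[C@@H]2CO[Si](C)(C)C(C)(C)C)ccc1O[Si](C)(C)C(C)(C)C | intermediate
8 | (1S,2R,3S,4S)-2-(TBSO-methyl)-3-(hydroxymethyl)-1,4-bis(4-TBSO-3-methoxyphenyl)butane-1,4-diol | COc1cc([C@@H](O)[C@@H](CO[Si](C)(C)C(C)(C)C)[C@@H](CO)[C@H](O)c2ccc(O[Si](C)(C)C(C)(C)C)c(OC)c2)ccc1O[Si](C)(C)C(C)(C)C | intermediate
9 | tris-TBS ether of the target: (S)-[(3S,4R,5S)-5-(4-TBSO-3-methoxyphenyl)-4-(TBSO-methyl)oxolan-3-yl](4-TBSO-3-methoxyphenyl)methanol | COc1cc([C@H]2OC[C@@H]([C@H](O)c3ccc(O[Si](C)(C)C(C)(C)C)c(OC)c3)[C@@H]2CO[Si](C)(C)C(C)(C)C)ccc1O[Si](C)(C)C(C)(C)C | intermediate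
10 | (S)-[(3S,4R,5S)-5-(4-hydroxy-3-methoxyphenyl)-4-(hydroxymethyl)oxolan-3-yl](4-hydroxy-3-methoxyphenyl)methanol | COc1cc([C@H]2OC[C@@H]([C@H](O)c3ccc(O)c(OC)c3)[C@@H]2CO)ccc1O | target

## Summary

Total steps: 6. Longest linear sequence: 6 (from **1**).

Steps most likely to fail, each with a fallback:

1. **Step 2 (proposed new dehydroxymethylative arylation).** Risks are slow β-scission to an α-acyloxy radical, competing C–H abstraction, or low trans selectivity. Fallback (known chemistry): oxidise the C6 carbinol of **3** to the lactone carboxylic acid (TEMPO/PhI(OAc)2), then use the established Ir/Ni photoredox decarboxylative arylation of α-oxy acids with **4** to reach the same trans lactone **5**.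
2. **Step 3 (anti/syn selectivity at C7′).** Lithium lactone aldols with aryl aldehydes can give modest anti:syn ratios. Fallback: C-acylate the enolate of **5** with the 4-TBSO-3-methoxybenzoyl imidazolide to give the β-keto lactone, then set C7′ by diastereoselective ketone reduction (bulky non-chelating hydride, or Zn(BH4)2 if the chelate sense is the one needed).
3. **Step 5 (chemoselective ring closure).** Sulfonylation of a benzylic hydroxyl would ionise and scramble C7 or C7′. Fallback: avoid ring opening altogether by silylating the 7′-OH of **7**, reducing the lactone to the lactol with DIBAL-H, and deoxygenating the lactol with Et3SiH/BF3·OEt2 at −78 °C to give the THF directly.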